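**Retrosynthetic overview**
1. Asterelin A is reached by O-demethylation of its dimethyl ether. The dimethyl ether is disconnected at the dibenzofuran biaryl bond C-9a–C-9b (dibenzofuran numbering), which lies inside the 18-membered ring.
2. This bond joins the ring-A carbon flanked by the ether oxygen and an ethano bridge to the ring-B carbon ortho to that oxygen and para to the other bridge. Cutting it leaves rings A and B hinged only by oxygen, in a flexible 19-membered bis(diaryl ether) macrocycle with two CH2CH2 bridges and Br on the ring-A carbon.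
3. The 19-membered ring is closed at the B–C bridge by an intramolecular Wittig reaction and diimide reduction. The A–D bridge comes from an earlier intermolecular Wittig reaction and diimide reduction.
4. Ring B carries a methyl ester and ring C a nitrile, so that one DIBAL-H treatment gives the alcohol and the aldehyde for the second bridge without protecting groups. The AB ether is made by Ullmann coupling and bromination para to OMe, the CD ether by SNAr.
5. Ring order: four purchased benzene rings, then the 19-membered macrocycle (step 10), then the furan ring with contraction to 18 members (step 12).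

Key step: step 12

Assumption: the given structure has no stereocentre and no specified stereo element, so no stereocontrol is needed; the two stilbenes (11, 17) are carried as E/Z mixtures because both isomers converge on reduction.

**Route**

Step 1
Reactants: 1 3-hydroxy-5-methoxybenzaldehyde; 2 methyl 3-bromobenzoate
Product: 3 methyl 3-(3-formyl-5-methoxyphenoxy)benzoate
Conditions: CuI (cat.), N,N-dimethylglycine·HCl (cat.), Cs2CO3, 1,4-dioxane, 90 °C
Reagents that add atoms: none
Why: Cu(I)/amino acid-catalysed Ullmann diaryl ether synthesis couples the phenoxide of 1 with the electron-poor aryl bromide 2, and the non-enolisable aldehyde and the methyl ester tolerate Cs2CO3 in dioxane.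

Step 2
Reactants: 3 methyl 3-(3-formyl-5-methoxyphenoxy)benzoate
Product: 4 methyl 3-(2-bromo-3-formyl-5-methoxyphenoxy)benzoate
Conditions: NBS, MeCN, rt
Reagents that add atoms: N-bromosuccinimide, O=C1CCC(=O)N1Br
Why: Electrophilic aromatic bromination of ring A should go para to the methoxy group (the stronger donor) and ortho to the weaker aryloxy donor, as in the 2-bromination of 3,5-dialkoxybenzaldehydes, while ring B is deactivated by its ester.

Step 3
Reactants: 5 3-hydroxy-4-methoxybenzonitrile; 6 4-fluorobenzaldehyde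
Product: 7 3-(4-formylphenoxy)-4-methoxybenzonitrile
Conditions: K2CO3, DMF, 130 °C
Reagents that add atoms: none
Why: SNAr, in which the phenoxide of 5 displaces fluoride para to the formyl group of 6 and the nitrile is inert.

Step 4
Reactants: 7 3-(4-formylphenoxy)-4-methoxybenzonitrile
Product: 8 3-[4-(hydroxymethyl)phenoxy]-4-methoxybenzonitrile
Conditions: NaBH4, MeOH, 0 °C
Reagents that add atoms: none
Why: Chemoselective borohydride reduction of the aldehyde, which leaves the aryl nitrile untouched.

Step 5
Reactants: 8 3-[4-(hydroxymethyl)phenoxy]-4-methoxybenzonitrile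
Product: 9 [4-(5-cyano-2-methoxyphenoxy)benzyl]triphenylphosphonium bromide
Conditions: PPh3·HBr, MeCN, reflux
Reagents that add atoms: triphenylphosphine hydrobromide, [Br-].[PH+](c1ccccc1)(c1ccccc1)c1ccccc1
Why: Direct alcohol-to-phosphonium salt conversion, in which the para-aryloxy benzylic alcohol is activated by HBr and captured by triphenylphosphine, under conditions that spare the nitrile and the ethers.

Step 6
Reactants: 9 [4-(5-cyano-2-methoxyphenoxy)benzyl]triphenylphosphonium bromide; 4 methyl 3-(2-bromo-3-formyl-5-methoxyphenoxy)benzoate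
Product: 11 methyl 3-(2-bromo-3-{2-[4-(5-cyano-2-methoxyphenoxy)phenyl]ethenyl}-5-methoxyphenoxy)benzoate (E/Z mixture), via phosphorus ylide 10 (not isolated)
Conditions: NaHMDS, THF, 0 °C; then 4, 0 °C to rt
Reagents that add atoms: none
Why: Wittig olefination of the semi-stabilised benzylic ylide with the aldehyde of 4, which reacts far faster than the ester; the alkene geometry is irrelevant because the double bond is reduced next.

Step 7
Reactants: 11 methyl 3-(2-bromo-3-{2-[4-(5-cyano-2-methoxyphenoxy)phenyl]ethenyl}-5-methoxyphenoxy)benzoate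
Product: 12 methyl 3-(2-bromo-3-{2-[4-(5-cyano-2-methoxyphenoxy)phenyl]ethyl}-5-methoxyphenoxy)benzoate
Conditions: TsNHNH2, NaOAc, DME–H2O, reflux
Reagents that add atoms: none
Why: Diimide reduction transfers H2 only to the nonpolar C=C bond, so the aryl bromide, nitrile and ester survive where catalytic hydrogenation would risk debromination.

Step 8
Reactants: 12 methyl 3-(2-bromo-3-{2-[4-(5-cyano-2-methoxyphenoxy)phenyl]ethyl}-5-methoxyphenoxy)benzoate
Product: 14 3-[4-(2-{2-bromo-3-[3-(hydroxymethyl)phenoxy]-5-methoxyphenyl}ethyl)phenoxy]-4-methoxybenzaldehyde, via aldimine 13 (not isolated)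
Conditions: DIBAL-H (excess), CH2Cl2, −78 to 0 °C; then 1 M HCl, rt
Reagents that add atoms: water, O
Why: DIBAL-H reduction takes the methyl ester to the benzylic alcohol and the nitrile only to the aldimine stage, which aqueous acid hydrolyses to the aldehyde, so both ends of the second bridge are unmasked in one operation.

Step 9
Reactants: 14 3-[4-(2-{2-bromo-3-[3-(hydroxymethyl)phenoxy]-5-methoxyphenyl}ethyl)phenoxy]-4-methoxybenzaldehyde
Product: 15 {3-[2-bromo-3-(2-{4-[5-formyl-2-methoxyphenoxy]phenyl}ethyl)-5-methoxyphenoxy]benzyl}triphenylphosphonium bromide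
Conditions: PPh3·HBr, MeCN, reflux
Reagents that add atoms: triphenylphosphine hydrobromide, [Br-].[PH+](c1ccccc1)(c1ccccc1)c1ccccc1
Why: Direct conversion of the benzylic alcohol into its phosphonium bromide by substitution at the benzylic carbon; the aryl aldehyde is engaged only reversibly and should be returned on work-up.

Step 10
Reactants: 15 {3-[2-bromo-3-(2-{4-[5-formyl-2-methoxyphenoxy]phenyl}ethyl)-5-methoxyphenoxy]benzyl}triphenylphosphonium bromide
Product: 17 19-membered macrocyclic stilbene (E/Z mixture; 18 with CH=CH in place of the ring-B/ring-C CH2CH2 bridge), via phosphorus ylide 16 (not isolated)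
Conditions: NaOMe, CH2Cl2, rt, high dilution (slow addition of 15)
Reagents that add atoms: none
Why: Intramolecular Wittig macrocyclisation under high dilution, the standard ring closure of bis(bibenzyl) seco-compounds; the meta-linked rings A, B and C let the 19-membered ring close without strain.

Step 11
Reactants: 17 19-membered macrocyclic stilbene
Product: 18 19-membered bromo macrocycle: ring A = 2-bromo-5-methoxy-1,3-phenylene (CH2CH2 to ring D at C-1, O to ring B at C-3); ring B = 1,3-phenylene (O, CH2CH2); ring C = 4-methoxy-1,3-phenylene (CH2CH2 from ring B at C-1, O to ring D at C-3); ring D = 1,4-phenylene (O, CH2CH2 to ring A)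
Conditions: TsNHNH2, NaOAc, DME–H2O, reflux
Reagents that add atoms: none
Why: Diimide reduction of the stilbene C=C bond, chosen again because it leaves intact the C–Br bond needed for the next step.

Step 12
Reactants: 18 19-membered bromo macrocycle
Product: 19 asterelin A dimethyl ether (18-membered macrocycle containing the dibenzofuran)
Conditions: Pd(OAc)2 (cat.), PCy3·HBF4 (cat.), PivOH (cat.), K2CO3, DMA, 130 °C
Reagents that add atoms: none
Why: Pd(0) from Pd(OAc)2/PCy3 adds oxidatively to the ring-A C–Br bond, pivalate-assisted concerted metalation–deprotonation of the ring-B C–H ortho to the ether oxygen follows through a six-membered palladacycle, and C–C reductive elimination forms the C-9a–C-9b bond. The closest known reaction type is the intramolecular direct arylation of o-halodiaryl ethers to dibenzofurans, run here across a macrocycle. The furan ring is closed by biaryl C–C bond formation between two sp2 carbons already hinged by the ether oxygen, and the same bond contracts the macrocycle transannularly from 19 to 18 members. No stereocentre is created. The step needs site selectivity among three C–H bonds within reach of palladium: the ring-B C–H para to the ethano bridge (wanted), the ring-B C–H flanked by oxygen and bridge, and a ring-D C–H ortho to the other bridge. The bromide fixes the ring-A terminus, the one-atom ether hinge favours the six-membered palladacycle over the seven-membered one needed to reach ring D, and the flanked ring-B site is hindered and would give a 16-membered ring (ring D a 15-membered one), so the less strained 18-membered dibenzofuran should prevail.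

Step 13
Reactants: 19 asterelin A dimethyl ether
Product: 20 asterelin A
Conditions: BBr3, CH2Cl2, −78 °C to rt; then H2O
Reagents that add atoms: none
Why: BBr3-mediated cleavage of both aryl methyl ethers (bromide attack at the methyl carbon, then hydrolysis on work-up), to which the diaryl ether, the dibenzofuran and the benzylic C–C bonds are inert.

**Compound list**
1 | 3-hydroxy-5-methoxybenzaldehyde | COc1cc(O)cc(C=O)c1 | starting material
2 | methyl 3-bromobenzoate | COC(=O)c1cccc(Br)c1 | starting material
3 | methyl 3-(3-formyl-5-methoxyphenoxy)benzoate | COC(=O)c1cccc(Oc2cc(OC)cc(C=O)c2)c1 | intermediate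
4 | methyl 3-(2-bromo-3-formyl-5-methoxyphenoxy)benzoate | COC(=O)c1cccc(Oc2cc(OC)cc(C=O)c2Br)c1 | intermediate
5 | 3-hydroxy-4-methoxybenzonitrile | COc1ccc(C#N)cc1O | starting material
6 | 4-fluorobenzaldehyde | O=Cc1ccc(F)cc1 | starting material
7 | 3-(4-formylphenoxy)-4-methoxybenzonitrile | COc1ccc(C#N)cc1Oc1ccc(C=O)cc1 | intermediate
8 | 3-[4-(hydroxymethyl)phenoxy]-4-methoxybenzonitrile | COc1ccc(C#N)cc1Oc1ccc(CO)cc1 | intermediate
9 | [4-(5-cyano-2-methoxyphenoxy)benzyl]triphenylphosphonium bromide | COc1ccc(C#N)cc1Oc1ccc(C[P+](c2ccccc2)(c2ccccc2)c2ccccc2)cc1.[Br-] | intermediate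
10 | [4-(5-cyano-2-methoxyphenoxy)benzylidene]triphenylphosphorane (ylide, not isolated) | COc1ccc(C#N)cc1Oc1ccc(C=P(c2ccccc2)(c2ccccc2)c2ccccc2)cc1 | intermediate
11 | methyl 3-(2-bromo-3-{2-[4-(5-cyano-2-methoxyphenoxy)phenyl]ethenyl}-5-methoxyphenoxy)benzoate (E/Z mixture, geometry undefined) | COC(=O)c1cccc(Oc2cc(OC)cc(C=Cc3ccc(Oc4cc(C#N)ccc4OC)cc3)c2Br)c1 | intermediate
12 | methyl 3-(2-bromo-3-{2-[4-(5-cyano-2-methoxyphenoxy)phenyl]ethyl}-5-methoxyphenoxy)benzoate | COC(=O)c1cccc(Oc2cc(OC)cc(CCc3ccc(Oc4cc(C#N)ccc4OC)cc3)c2Br)c1 | intermediate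
13 | N–H aldimine of 14 (not isolated) | OCc1cccc(Oc2cc(OC)cc(CCc3ccc(Oc4cc(C=N)ccc4OC)cc3)c2Br)c1 | intermediate
14 | 3-[4-(2-{2-bromo-3-[3-(hydroxymethyl)phenoxy]-5-methoxyphenyl}ethyl)phenoxy]-4-methoxybenzaldehyde | OCc1cccc(Oc2cc(OC)cc(CCc3ccc(Oc4cc(C=O)ccc4OC)cc3)c2Br)c1 | intermediate
15 | {3-[2-bromo-3-(2-{4-[5-formyl-2-methoxyphenoxy]phenyl}ethyl)-5-methoxyphenoxy]benzyl}triphenylphosphonium bromide | [Br-].O=Cc1ccc(OC)c(Oc2ccc(CCc3cc(OC)cc(Oc4cccc(C[P+](c5ccccc5)(c5ccccc5)c5ccccc5)c4)c3Br)cc2)c1 | intermediate
16 | ylide derived from 15 (not isolated) | O=Cc1ccc(OC)c(Oc2ccc(CCc3cc(OC)cc(Oc4cccc(C=P(c5ccccc5)(c5ccccc5)c5ccccc5)c4)c3Br)cc2)c1 | intermediate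
17 | 19-membered macrocyclic stilbene (E/Z mixture, geometry undefined) | COc1cc2c(Br)c(c1)Oc1cc(ccc1)C=Cc1ccc(OC)c(c1)Oc1ccc(cc1)CC2 | intermediate
18 | 19-membered bromo bis(diaryl ether) macrocycle | COc1cc2c(Br)c(c1)Oc1cc(ccc1)CCc1ccc(OC)c(c1)Oc1ccc(cc1)CC2 | intermediate
19 | asterelin A dimethyl ether | COc1cc2c3c(c1)oc1cc(ccc13)CCc1ccc(OC)c(c1)Oc1ccc(cc1)CC2 | intermediate
20 | asterelin A | Oc1cc2c3c(c1)oc1cc(ccc13)CCc1ccc(O)c(c1)Oc1ccc(cc1)CC2 | target

**Step count**
Total: 13 steps. Longest linear sequence: 11 steps (steps 3–13, from 5 and 6).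

**Steps most likely to fail**

Step 12. Oxidative addition at the doubly ortho-substituted, electron-rich bromide may be slow enough that protodebromination takes over. C–H metalation may also stray to ring D (six-membered closure) or to the flanked ring-B site. The fallback builds the dibenzofuran before the macrocycle. It sets out from 4: the same Pd(OAc)2/PCy3·HBF4/K2CO3/DMA direct arylation on this simple o-bromodiaryl ether, which has no ring D, should give methyl 9-formyl-7-methoxydibenzo[b,d]furan-3-carboxylate F1. Wittig reaction of F1 with ylide 10 (NaHMDS, THF) should give the stilbene methyl 9-{2-[4-(5-cyano-2-methoxyphenoxy)phenyl]ethenyl}-7-methoxydibenzo[b,d]furan-3-carboxylate F2, and diimide reduction the bibenzyl methyl 9-{2-[4-(5-cyano-2-methoxyphenoxy)phenyl]ethyl}-7-methoxydibenzo[b,d]furan-3-carboxylate F3. DIBAL-H followed by aqueous HCl should pass through the N–H aldimine F4 to 3-[4-(2-{7-(hydroxymethyl)-3-methoxydibenzo[b,d]furan-1-yl}ethyl)phenoxy]-4-methoxybenzaldehyde F5. PPh3·HBr should give ({9-[2-{4-(5-formyl-2-methoxyphenoxy)phenyl}ethyl]-7-methoxydibenzo[b,d]furan-3-yl}methyl)triphenylphosphonium bromide F6. NaOMe under high dilution should close the ring through the ylide of the dibenzofuran seco-aldehyde F7 to the 18-membered didehydro-asterelin A dimethyl ether F8 (E/Z), and diimide reduction of F8 comes back to the route at 19. The risk then moves to closing an 18-membered ring onto a rigid dibenzofuran.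

Step 10. Intermolecular Wittig reaction may compete with ring closure and give oligomers. The fallback is a McMurry macrocyclisation. It sets out from 14: MnO2 in CH2Cl2 should oxidise the benzylic alcohol to the dialdehyde 3-[4-(2-{2-bromo-3-(3-formylphenoxy)-5-methoxyphenyl}ethyl)phenoxy]-4-methoxybenzaldehyde F9. Reductive carbonyl coupling with TiCl4/Zn in refluxing THF under high dilution, which aryl bromides generally survive, should then give the macrocyclic stilbene and return to the route at 17.

Step 2. Bromination may go in part para to the aryloxy group (between CHO and OMe) and give regioisomers that are hard to separate. The fallback installs bromine before the ether is made, directed by the free phenol. It sets out from 1: amine-mediated ortho-bromination (NBS, cat. iPr2NH, CH2Cl2, 0 °C) should go to the site that is both ortho to OH and para to OMe and give 2-bromo-3-hydroxy-5-methoxybenzaldehyde F10. Chan–Lam coupling of F10 with [3-(methoxycarbonyl)phenyl]boronic acid (COC(=O)c1cccc(B(O)O)c1; Cu(OAc)2, pyridine, 4 Å MS, CH2Cl2, air, rt), which tolerates the aryl bromide, comes back to the route at 4.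

**Further compounds**
F1 | step 12 | methyl 9-formyl-7-methoxydibenzo[b,d]furan-3-carboxylate | COc1cc(C=O)c2c(c1)oc1cc(ccc12)C(=O)OC
F2 | step 12 | methyl 9-{2-[4-(5-cyano-2-methoxyphenoxy)phenyl]ethenyl}-7-methoxydibenzo[b,d]furan-3-carboxylate (E/Z) | COc1cc(C=Cc3ccc(Oc4cc(C#N)ccc4OC)cc3)c2c(c1)oc1cc(ccc12)C(=O)OC
F3 | step 12 | methyl 9-{2-[4-(5-cyano-2-methoxyphenoxy)phenyl]ethyl}-7-methoxydibenzo[b,d]furan-3-carboxylate | COc1cc(CCc3ccc(Oc4cc(C#N)ccc4OC)cc3)c2c(c1)oc1cc(ccc12)C(=O)OC
F4 | step 12 | N–H aldimine of F5 | COc1cc(CCc3ccc(Oc4cc(C=N)ccc4OC)cc3)c2c(c1)oc1cc(ccc12)CO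
F5 | step 12 | 3-[4-(2-{7-(hydroxymethyl)-3-methoxydibenzo[b,d]furan-1-yl}ethyl)phenoxy]-4-methoxybenzaldehyde | COc1cc(CCc3ccc(Oc4cc(C=O)ccc4OC)cc3)c2c(c1)oc1cc(ccc12)CO
F6 | step 12 | ({9-[2-{4-(5-formyl-2-methoxyphenoxy)phenyl}ethyl]-7-methoxydibenzo[b,d]furan-3-yl}methyl)triphenylphosphonium bromide | [Br-].COc1cc(CCc3ccc(Oc4cc(C=O)ccc4OC)cc3)c2c(c1)oc1cc(ccc12)C[P+](c1ccccc1)(c1ccccc1)c1ccccc1
F7 | step 12 | ylide of the dibenzofuran seco-aldehyde | COc1cc(CCc3ccc(Oc4cc(C=O)ccc4OC)cc3)c2c(c1)oc1cc(ccc12)C=P(c1ccccc1)(c1ccccc1)c1ccccc1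
F8 | step 12 | 18-membered didehydro-asterelin A dimethyl ether (ring-B/ring-C bridge CH=CH, E/Z) | COc1cc2c3c(c1)oc1cc(ccc13)C=Cc1ccc(OC)c(c1)Oc1ccc(cc1)CC2
F9 | step 10 | 3-[4-(2-{2-bromo-3-(3-formylphenoxy)-5-methoxyphenyl}ethyl)phenoxy]-4-methoxybenzaldehyde | O=Cc1cccc(Oc2cc(OC)cc(CCc3ccc(Oc4cc(C=O)ccc4OC)cc3)c2Br)c1
F10 | step 2 | 2-bromo-3-hydroxy-5-methoxybenzaldehyde | COc1cc(O)c(Br)c(C=O)c1
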